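**Compound numbers used throughout**

1 4-acetoxybenzoic acid · 2 4-acetoxybenzoyl chloride · 3 mono-tert-butyl malonate · 4 β-keto ester · 5 (R)-β-hydroxy ester · 6 3,4,5-trimethoxyphenol · 7 (S)-aryl ether tert-butyl ester · 8 (S)-aryl ether acid (precursor of the key step) · 9 its mixed trifluoroacetic anhydride (not isolated) · 10 (2S)-4'-acetoxy-5,6,7-trimethoxyflavanone (product of the key step) · 11 its 8-iodide · 12 the 5-hydroxy-8-iodide · 13 tributyl(prenyl)stannane · 14 the 8-prenyl 4'-acetate · 15 target

## Analysis of the target

Target 15 is a (2S)-flavanone: a benzene ring A fused to a dihydropyran-4-one ring C, with a 4-hydroxyphenyl ring B on C2. Ring A has no hydrogen left. C5 carries a hydroxyl hydrogen-bonded to the C4 carbonyl, C6 and C7 carry methoxy groups, C8 a 3-methylbut-2-enyl (prenyl) group and C8a the ring oxygen O1. C2 is the only stereocentre, so there is no relative configuration to control. It is, however, benzylic, bears O1 and lies β to the C4 carbonyl, which makes it the most fragile atom of the molecule. Base opens ring C by retro-oxa-Michael reaction to the achiral 2'-hydroxychalcone, a 4'-phenoxide can expel O1 through a quinone methide, and acid can ionise the C2–O1 bond once ring B is electron-rich; each path ends in racemisation. The prenyl double bond rules out hydrogenolysis and strong acid late in the route, and the phenols must be released without base. The difficulty is to set C2 and carry it through the construction of a fully substituted ring A, to tell the C5 oxygen from those on C6 and C7, and to place the prenyl group on C8. The strategy rests on the fact that O1 and the oxygens on C5, C6 and C7 are the four oxygens of 3,4,5-trimethoxyphenol 6. Its two ring carbons ortho to the hydroxyl are equivalent, and each is activated by the hydroxyl, an ortho methoxy group and a para methoxy group. One becomes C4a and the other C8, so the C4–C4a bond can be made after the C2–O1 stereocentre has been fixed in the open-chain acid 8.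

## Retrosynthetic reasoning

**15 ⇒ 14 (acyl–oxygen bond at O4').** Ring B must carry an electron-poor oxygen substituent for as long as C2 is an open-chain benzylic ether, and that substituent must leave without base. An aryl sulfonate would be more robust, but it comes off only with hydroxide, alkoxide or amide bases, under which a flavanone opens and recloses as the racemate. An acetate is electron-withdrawing enough and leaves at neutral pH, so 14 is the last intermediate. The price is that every earlier step has to avoid hydroxide, alkoxides and nucleophilic amines.

**14 ⇒ 12 + 13 (C8–CH2 bond).** C8 is the one carbon of ring A not accounted for by 6, so the prenyl group is attached there after the ring system exists. Electrophilic prenylation of the phenol would need acid and gives O-alkylated and rearranged products. Cross-coupling of the aryl iodide 12 with stannane 13 needs neither acid nor base, which the C2 stereocentre and the acetate both require.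

**12 ⇒ 11 ⇒ 10 (O–CH3 bond at C5, then C8–I bond).** The C5 methoxy group is the only one peri to the C4 carbonyl, so a chelating boron Lewis acid can remove it selectively. No differentiated protecting group is therefore needed on 6, and its symmetry is kept for the key step. The demethylation is placed before the prenyl group arrives so that the alkene never meets a Lewis acid. Iodination of 10 can only go to C8, the single free position of ring A.

**10 ⇒ 8 via 9 (C4–C4a bond, the key disconnection).** Cutting the aryl ketone bond turns ring C into the 3-aryl-3-aryloxypropanoic acid 8. This is the place to cut because the aryloxy group of 8 is locally symmetric, so acylation has no regiochemical question. The other ring C bond, C2–O1, would have to be closed under conditions that equilibrate C2. What is gained is that C2 is set by reliable open-chain chemistry and only watches the ring closure. The forward reaction must acylate a very nucleophilic arene through the mixed anhydride 9 without ionising or eliminating the benzylic ether.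

**8 ⇒ 7 ⇒ 5 + 6 (O-tert-butyl bond, then C2–O1 bond).** The acid is masked as a tert-butyl ester because that ester is released by acid; hydroxide would remove the acetate and could expel the aryloxide by β-elimination. The C2–O1 bond is formed by Mitsunobu displacement of the (R)-alcohol 5 by phenol 6, which inverts C2 to (S). The acetoxy group on ring B keeps the displacement bimolecular.

**5 ⇒ 4 ⇒ 2 + 3, and 2 ⇒ 1.** The stereocentre comes from asymmetric transfer hydrogenation of the aryl ketone 4. The ketone is assembled by magnesium-mediated acylation of the malonic half ester 3 with acid chloride 2, which is made from the acid 1. Both operations run without strong base.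

## Alternatives that were turned down

**Alternative 1: ring A by cyclobutenone–ynol ether benzannulation.** The C4a–C5 and C8–C8a bonds are cut, so ring A is built instead of bought. In the forward key step 3,4-dimethoxy-2-prenylcyclobutenone A1 opens thermally to a vinylketene. This adds to the ethynyl ether A2 of the (S)-benzylic alcohol, and 4π opening followed by 6π closure gives the pentasubstituted phenol A3.
- For: every substituent of ring A is placed by construction. The prenyl group is on C8 and the C5 oxygen is already a free phenol, so no halogenation, cross-coupling or selective demethylation is needed. On this point it is stronger than the chosen route.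
- Against: A2 is an alkynyl ether of a secondary benzylic alcohol with β-hydrogens. Such ethers fragment by a retro-ene path near the temperature the cyclobutenone needs to open, which would destroy the stereocentre.
- Against: the electron-rich silyloxy ring B makes the benzylic ether easy to ionise.
- Against: A1 and A2 each need a synthesis of their own. After A3, ring C is still open: the primary silyl ether must be removed, oxidised to the acid and acylated onto C4a, now with a prenyl group and an activated ring B present.
- Comparison: the chosen route does the same acylation earlier, on a substrate without alkene and with a deactivated ring B, and buys ring A. It gives up the built-in differentiation of C5 and C8 and pays with three late steps on ring A.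

**Alternative 2: ring C closed by C–O coupling at C8a.** The O1–C8a bond is cut. In the forward key step the (S)-alcohol of bromo alcohol A4 is coupled intramolecularly with the aryl bromide under Pd(OAc)2, a bulky di-tert-butylbiarylphosphine and Cs2CO3, giving the protected flavan-4-ol A5.
- For: the C2–O bond is formed with retention from an alcohol made by ketone reduction. No acid comes near C2, and ring B can carry a simple silyl ether. Here it is stronger than the chosen route.
- Against: the bromide of A4 sits between the prenyl group and a branched benzylic chain on an electron-rich ring. Oxidative addition is slow, and the hindered reductive elimination competes with β-hydride elimination of the secondary alkoxide.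
- Against: A4 is a hexasubstituted benzene that must be assembled with full regiocontrol.
- Against: C4 is carried at the alcohol level, so a protection and a later oxidation are added, followed by C5 demethylation with the prenyl group present.
- Comparison: the chosen route needs no regiocontrol on ring A, keeps C4 at the ketone level and is several steps shorter. In exchange it accepts an acid-mediated ring closure.

**Alternative 3: ring C by silyl enol ether ring-closing metathesis.** The C3–C4 bond is cut at the enol ether level. In the forward key step diene A6, with an (S)-1-arylallyl group on O1 and a 1-silyloxyvinyl group on C4a, is closed by the second-generation Grubbs catalyst RuCl2(H2IMes)(PCy3)(=CHPh). This gives the flavanone silyl enol ether A7 with loss of the two terminal methylene groups.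
- For: the closure is neutral, and hydrolysis of A7 gives the ketone directly. It is gentler on C2 than an acylation.
- Against: the ether of A6 is both allylic and benzylic on a phenol oxygen with a free ortho carbon. It can ionise or undergo aromatic Claisen rearrangement, and making it by displacement on a 1-arylallyl alcohol invites allylic transposition.
- Against: the metathesis must engage a 1,1-disubstituted, electron-rich enol ether flanked by two ortho substituents, which is the slow case for this catalyst.
- Against: the silyloxyvinyl group presupposes an aryl methyl ketone ortho to the ether oxygen, so 6 has to be acylated anyway. After A7, C8 prenylation, C5 demethylation and deprotection remain as in the chosen route.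
- Comparison: nothing is saved in step count, and the precursor is more fragile than the saturated acid 8.

Key step: step 6

Assumptions: 1, 3, 6 and 13 are purchased (1 is otherwise the O-acetate of 4-hydroxybenzoic acid, and 13 is the stannylation product of prenyl bromide). The sense of induction in step 3 is assigned by analogy with aryl alkyl ketones and would be checked on 5 before going on.

## Route

Step 1
Reactants: 1 4-acetoxybenzoic acid
Product: 2 4-acetoxybenzoyl chloride
Conditions: (COCl)2 (1.3 equiv), DMF (cat.), CH2Cl2, 0 °C → rt; evaporate, use crude
Reagents that add atoms: oxalyl chloride, O=C(Cl)C(Cl)=O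
Why: Acid chloride formation under Vilsmeier catalysis is neutral toward the aryl acetate, and the by-products are gases, so crude 2 can be used directly.

Step 2
Reactants: 2 4-acetoxybenzoyl chloride; 3 mono-tert-butyl malonate
Product: 4 tert-butyl 3-(4-acetoxyphenyl)-3-oxopropanoate
Conditions: 3 (2.0 equiv), MgCl2 (2.5 equiv), Et3N (5 equiv), MeCN, 0 °C → rt; then 2, 0 °C → rt; 10% aq. citric acid
Reagents that add atoms: none
Why: Magnesium-mediated C-acylation of a malonic half ester (Masamune-type decarboxylative Claisen condensation): the chelated magnesium enolate of 3 is acylated by 2 and the acylmalonate loses CO2 on mild acid work-up, so the aryl acetate never meets a strong base.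

Step 3
Reactants: 4 tert-butyl 3-(4-acetoxyphenyl)-3-oxopropanoate
Product: 5 tert-butyl (3R)-3-(4-acetoxyphenyl)-3-hydroxypropanoate
Conditions: RuCl(p-cymene)[(R,R)-TsDPEN] (1 mol%), HCO2H/Et3N (5:2), EtOAc, 30 °C
Reagents that add atoms: none
Why: Noyori–Ikariya asymmetric transfer hydrogenation of an aryl ketone; the (R,R)-diamine complex delivers hydride to the face that gives (R)-1-arylalkanols, and since CH2CO2tBu takes the place of the alkyl group and ranks below aryl, the new carbinol centre should be (R). The weakly acidic formate medium at 30 °C should spare both the aryl acetate and the tert-butyl ester, which a hot alcoholic hydrogenation would not guarantee.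

Step 4
Reactants: 5 tert-butyl (3R)-3-(4-acetoxyphenyl)-3-hydroxypropanoate; 6 3,4,5-trimethoxyphenol
Product: 7 tert-butyl (3S)-3-(4-acetoxyphenyl)-3-(3,4,5-trimethoxyphenoxy)propanoate
Conditions: PPh3 (1.5 equiv), DIAD (1.5 equiv), 6 (1.5 equiv), toluene, 0 °C → rt
Reagents that add atoms: none
Why: Mitsunobu etherification: phenol 6 is acidic enough to protonate the betaine and displaces the oxyphosphonium group by SN2 with inversion, turning (R)-5 into (S)-7. The acetoxy group keeps the benzylic carbon from ionising, so the displacement should stay stereospecific, and the low temperature holds back elimination to the cinnamate.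

Step 5
Reactants: 7 tert-butyl (3S)-3-(4-acetoxyphenyl)-3-(3,4,5-trimethoxyphenoxy)propanoate
Product: 8 (3S)-3-(4-acetoxyphenyl)-3-(3,4,5-trimethoxyphenoxy)propanoic acid
Conditions: TFA/CH2Cl2 (1:4), Et3SiH (3 equiv), 0 °C → rt; evaporate, azeotrope with toluene
Reagents that add atoms: none
Why: Acidolysis of the tert-butyl ester (alkyl–oxygen cleavage) frees the acid without hydroxide, which would cleave the aryl acetate and could expel the aryloxide by E1cB. Et3SiH is a cation scavenger that keeps tert-butyl cation off the electron-rich ring, and the acetoxy-deactivated benzylic ether should not ionise in dilute TFA at this temperature.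

Step 6
Reactants: 8 (3S)-3-(4-acetoxyphenyl)-3-(3,4,5-trimethoxyphenoxy)propanoic acid
Product: 10 (2S)-4'-acetoxy-5,6,7-trimethoxyflavanone, via mixed trifluoroacetic anhydride 9 (not isolated)
Conditions: (CF3CO)2O (2.0 equiv), CH2Cl2, 0 °C → rt; cold aq. NaHCO3
Reagents that add atoms: trifluoroacetic anhydride, O=C(OC(=O)C(F)(F)F)C(F)(F)F (its trifluoroacetyl group sits only in 9 and leaves again on ring closure; 10 keeps no atom of it)
Why: Trifluoroacetic anhydride converts 8 into the mixed anhydride 9, whose acyl carbon (as such, or as the acylium ion formed by loss of trifluoroacetate under the TFA released) is attacked by the ring carbon ortho to the ether oxygen; loss of a proton from the arenium ion gives the aryl ketone and the C4–C4a bond. The closest known reaction type is the cyclisation of 3-aryloxypropanoic acids to chroman-4-ones with trifluoroacetic anhydride or polyphosphoric acid, an intramolecular Friedel–Crafts acylation. Ring C closes as a six-membered ring in a 6-exo-trig electrophilic aromatic substitution, exo with respect to the carbonyl that is attacked. No stereocentre is formed; C2 is a spectator, and its (S) configuration from step 4 should be retained because the C2–O1 bond is not touched. Regioselectivity is not in question: the two carbons ortho to the ether oxygen are equivalent, each activated by that oxygen, an ortho methoxy group and a para methoxy group, while ring B is deactivated and cannot reach the acyl carbon in a favourable ring size. The selectivity the step does need is acylation over ionisation or β-elimination of the benzylic aryl ether; the acetoxy group on ring B and the carbonyl β to C2 both destabilise a cation at C2, and the very nucleophilic arene allows activation at 0 °C without strong acid. The anhydride is kept near two equivalents so that the remaining C8–H of 10, now on a ring conjugated to the ketone, is not trifluoroacetylated.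

Step 7
Reactants: 10 (2S)-4'-acetoxy-5,6,7-trimethoxyflavanone
Product: 11 (2S)-4'-acetoxy-8-iodo-5,6,7-trimethoxyflavanone
Conditions: NIS (1.05 equiv), TFA (10 mol%), MeCN, 0 °C → rt, dark
Reagents that add atoms: N-iodosuccinimide, O=C1CCC(=O)N1I
Why: Electrophilic aromatic iodination at C8, the only unsubstituted carbon of ring A, which is ortho to O1 and to the C7 methoxy group and para to the C5 methoxy group; ring B carries the deactivating acetoxy group and should be left alone.

Step 8
Reactants: 11 (2S)-4'-acetoxy-8-iodo-5,6,7-trimethoxyflavanone
Product: 12 (2S)-4'-acetoxy-5-hydroxy-8-iodo-6,7-dimethoxyflavanone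
Conditions: BCl3 (1.0 M in CH2Cl2, 2.0 equiv), CH2Cl2, −78 → 0 °C; ice-water
Reagents that add atoms: none
Why: Chelation-controlled Lewis acid demethylation: boron binds the C4 carbonyl and the peri C5 methoxy oxygen in a six-membered chelate and chloride removes that methyl group only, leaving the C6 and C7 methoxy groups, the aryl acetate and the iodide. Ring B is still acylated, so the Lewis acid should not ionise C2–O1, and no alkene is present yet.

Step 9
Reactants: 12 (2S)-4'-acetoxy-5-hydroxy-8-iodo-6,7-dimethoxyflavanone; 13 tributyl(3-methylbut-2-en-1-yl)stannane
Product: 14 (2S)-4'-acetoxy-5-hydroxy-6,7-dimethoxy-8-(3-methylbut-2-en-1-yl)flavanone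
Conditions: Pd(PPh3)4 (10 mol%), 13 (1.5 equiv), toluene (degassed), 100 °C
Reagents that add atoms: none
Why: Stille coupling: oxidative addition of the palladium complex into the C8–I bond, transmetalation with the allylic stannane and reductive elimination at the unsubstituted allyl terminus should give the linear prenyl group. No base is present, so neither ring C nor the aryl acetate is put at risk, and the chelated 5-OH is tolerated.

Step 10
Reactants: 14 (2S)-4'-acetoxy-5-hydroxy-6,7-dimethoxy-8-(3-methylbut-2-en-1-yl)flavanone
Product: 15 (2S)-4',5-dihydroxy-6,7-dimethoxy-8-(3-methylbut-2-en-1-yl)flavanone (target)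
Conditions: NH4OAc (10 equiv), MeOH/H2O (4:1), rt
Reagents that add atoms: none
Why: A phenolic acetate is the most reactive acyl donor in the molecule and is cleaved by ammonium acetate in aqueous methanol at about neutral pH (acyl transfer to solvent). Neither a C3 enolate nor a 4'-phenoxide builds up under these conditions, so ring C should stay closed and C2 (S), and the prenyl group sees no acid.

## Compound list

1 | 4-acetoxybenzoic acid | CC(=O)Oc1ccc(cc1)C(=O)O | starting material
2 | 4-acetoxybenzoyl chloride | CC(=O)Oc1ccc(cc1)C(=O)Cl | intermediate
3 | mono-tert-butyl malonate (3-tert-butoxy-3-oxopropanoic acid) | CC(C)(C)OC(=O)CC(=O)O | starting material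
4 | tert-butyl 3-(4-acetoxyphenyl)-3-oxopropanoate | CC(=O)Oc1ccc(cc1)C(=O)CC(=O)OC(C)(C)C | intermediate
5 | tert-butyl (3R)-3-(4-acetoxyphenyl)-3-hydroxypropanoate | CC(=O)Oc1ccc(cc1)[C@H](O)CC(=O)OC(C)(C)C | intermediate
6 | 3,4,5-trimethoxyphenol | COc1cc(O)cc(OC)c1OC | starting material
7 | tert-butyl (3S)-3-(4-acetoxyphenyl)-3-(3,4,5-trimethoxyphenoxy)propanoate | COc1cc(O[C@H](c2ccc(OC(C)=O)cc2)CC(=O)OC(C)(C)C)cc(OC)c1OC | intermediate
8 | (3S)-3-(4-acetoxyphenyl)-3-(3,4,5-trimethoxyphenoxy)propanoic acid | COc1cc(O[C@H](c2ccc(OC(C)=O)cc2)CC(=O)O)cc(OC)c1OC | intermediate
9 | (3S)-3-(4-acetoxyphenyl)-3-(3,4,5-trimethoxyphenoxy)propanoic trifluoroacetic anhydride | COc1cc(O[C@H](c2ccc(OC(C)=O)cc2)CC(=O)OC(=O)C(F)(F)F)cc(OC)c1OC | intermediate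
10 | (2S)-4'-acetoxy-5,6,7-trimethoxyflavanone, 4-[(2S)-5,6,7-trimethoxy-4-oxochroman-2-yl]phenyl acetate | COc1c(OC)c2c(cc1OC)O[C@H](c1ccc(OC(C)=O)cc1)CC2=O | intermediate
11 | (2S)-4'-acetoxy-8-iodo-5,6,7-trimethoxyflavanone | COc1c(OC)c2c(c(I)c1OC)O[C@H](c1ccc(OC(C)=O)cc1)CC2=O | intermediate
12 | (2S)-4'-acetoxy-5-hydroxy-8-iodo-6,7-dimethoxyflavanone | COc1c(O)c2c(c(I)c1OC)O[C@H](c1ccc(OC(C)=O)cc1)CC2=O | intermediate
13 | tributyl(3-methylbut-2-en-1-yl)stannane | CCCC[Sn](CCCC)(CCCC)CC=C(C)C | starting material
14 | (2S)-4'-acetoxy-5-hydroxy-6,7-dimethoxy-8-(3-methylbut-2-en-1-yl)flavanone | COc1c(O)c2c(c(CC=C(C)C)c1OC)O[C@H](c1ccc(OC(C)=O)cc1)CC2=O | intermediate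
15 | (2S)-4',5-dihydroxy-6,7-dimethoxy-8-(3-methylbut-2-en-1-yl)flavanone | COc1c(O)c2c(c(CC=C(C)C)c1OC)O[C@H](c1ccc(O)cc1)CC2=O | target

## Step count and least certain steps

Total: 10 steps. Longest linear sequence: 10 steps (1 → 15); 3, 6 and 13 enter as purchased materials.

**Step 6 (key step).** The most likely failure is acid-promoted ionisation or β-elimination at the benzylic aryl ether competing with acylation. That would erode the enantiomeric purity at C2 or cleave the ether. If ring closure is slow, the trifluoroacetyl group may instead be transferred to the arene. Stronger activation (a sulfonic acid or a Lewis acid) would speed the closure but raise the first risk. The fallback makes the same bond by an anionic route with no acid. It sets out from 8. Bromination with NBS in MeCN at 0 °C should go to one of the two equivalent ortho carbons and give (3S)-3-(4-acetoxyphenyl)-3-(2-bromo-3,4,5-trimethoxyphenoxy)propanoic acid F1. Treatment of F1 with n-BuLi (2.1 equiv) in THF at −100 °C forms the lithium carboxylate and then the aryllithium by bromine–lithium exchange. The aryllithium adds to the carboxylate in a Parham cyclisation, and aqueous work-up releases the ketone, returning to the route at 10. This relies on the exchange at −100 °C outrunning attack on the aryl acetate.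

**Step 4.** The likely failures are elimination of the activated alcohol to the cinnamate (the ester α-hydrogens are acidic), a slow displacement by the electron-rich phenol, and acetyl transfer from ring B to the phenoxide. The fallback replaces the Mitsunobu reaction by ring opening of a β-lactone. It sets out from 5. TFA in CH2Cl2 gives (3R)-3-(4-acetoxyphenyl)-3-hydroxypropanoic acid F2. Benzenesulfonyl chloride in pyridine at 0 °C activates the carboxyl group and closes the lactone with retention at the carbinol carbon, giving (4R)-4-(4-acetoxyphenyl)oxetan-2-one F3. Phenol 6 with Cs2CO3 in DMF at 0 °C should open F3 at the benzylic carbon by SN2 alkyl–oxygen cleavage with inversion. This delivers the acid directly and returns to the route at 8, ahead of step 6.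

**Step 9.** The likely failures are slow oxidative addition at a di-ortho-substituted, electron-rich iodide with protodeiodination as the result, allylic transposition to the 1,1-dimethylallyl isomer, and migration of the double bond into conjugation. The fallback installs the prenyl group by a para-Claisen–Cope sequence and needs no iodide. It sets out from 10. BCl3 under the conditions of step 8 gives (2S)-4'-acetoxy-5-hydroxy-6,7-dimethoxyflavanone F4. Mitsunobu alkylation of the 5-hydroxyl with 3-methylbut-2-en-1-ol (PPh3, DIAD, THF) gives (2S)-4'-acetoxy-6,7-dimethoxy-5-(3-methylbut-2-en-1-yloxy)flavanone F5. Tris(6,6,7,7,8,8,8-heptafluoro-2,2-dimethyloctane-3,5-dionato)europium, Eu(fod)3, in CHCl3 at 60 °C should then promote a [3,3] shift to the blocked ortho carbon C6 followed by a Cope shift to C8. Tautomerisation gives the 5-hydroxy-8-prenyl compound, returning to the route at 14.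

**Step 10.** The likely failures are slow acyl transfer, or partial ring opening and racemisation of the freed 4'-hydroxyflavanone if the medium drifts basic. The fallback removes the acetate before the alkene is present, where acid can be used. It sets out from 12. HCl in MeOH (from acetyl chloride, 0 °C → rt) cleaves the acetate by acid-catalysed transesterification; flavanones hold their configuration in acid. This gives (2S)-4',5-dihydroxy-8-iodo-6,7-dimethoxyflavanone F6. Stille coupling of F6 with 13 under the conditions of step 9 then reaches 15 directly, so the last step is a base-free C–C coupling.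

## Further compounds

F1 | step 6 | (3S)-3-(4-acetoxyphenyl)-3-(2-bromo-3,4,5-trimethoxyphenoxy)propanoic acid | COc1cc(O[C@H](c2ccc(OC(C)=O)cc2)CC(=O)O)c(Br)c(OC)c1OC
F2 | step 4 | (3R)-3-(4-acetoxyphenyl)-3-hydroxypropanoic acid | CC(=O)Oc1ccc(cc1)[C@H](O)CC(=O)O
F3 | step 4 | (4R)-4-(4-acetoxyphenyl)oxetan-2-one | CC(=O)Oc1ccc(cc1)[C@H]1CC(=O)O1
F4 | step 9 | (2S)-4'-acetoxy-5-hydroxy-6,7-dimethoxyflavanone | COc1c(O)c2c(cc1OC)O[C@H](c1ccc(OC(C)=O)cc1)CC2=O
F5 | step 9 | (2S)-4'-acetoxy-6,7-dimethoxy-5-(3-methylbut-2-en-1-yloxy)flavanone | COc1c(OCC=C(C)C)c2c(cc1OC)O[C@H](c1ccc(OC(C)=O)cc1)CC2=O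
F6 | step 10 | (2S)-4',5-dihydroxy-8-iodo-6,7-dimethoxyflavanone | COc1c(O)c2c(c(I)c1OC)O[C@H](c1ccc(O)cc1)CC2=O
A1 | alternative 1 | 3,4-dimethoxy-2-(3-methylbut-2-en-1-yl)cyclobut-2-en-1-one (racemic at C4) | COC1C(=O)C(CC=C(C)C)=C1OC
A2 | alternative 1 | tert-butyl{(3S)-3-(ethynyloxy)-3-[4-(triisopropylsilyloxy)phenyl]propoxy}dimethylsilane | C#CO[C@H](c1ccc(O[Si](C(C)C)(C(C)C)C(C)C)cc1)CCO[Si](C)(C)C(C)(C)C
A3 | alternative 1 | (S)-5-[3-(tert-butyldimethylsilyloxy)-1-(4-(triisopropylsilyloxy)phenyl)propoxy]-2,3-dimethoxy-4-(3-methylbut-2-en-1-yl)phenol | COc1c(O)cc(O[C@H](c2ccc(O[Si](C(C)C)(C(C)C)C(C)C)cc2)CCO[Si](C)(C)C(C)(C)C)c(CC=C(C)C)c1OC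
A4 | alternative 2 | (1S)-3-[2-bromo-4,5,6-trimethoxy-3-(3-methylbut-2-en-1-yl)phenyl]-1-[4-(tert-butyldimethylsilyloxy)phenyl]-3-(triethylsilyloxy)propan-1-ol, either C3 epimer | COc1c(OC)c(C(O[Si](CC)(CC)CC)C[C@H](O)c2ccc(O[Si](C)(C)C(C)(C)C)cc2)c(Br)c(CC=C(C)C)c1OC
A5 | alternative 2 | (2S)-5,6,7-trimethoxy-8-(3-methylbut-2-en-1-yl)-4'-(tert-butyldimethylsilyloxy)-4-(triethylsilyloxy)flavan, either C4 epimer | COc1c(OC)c2c(c(CC=C(C)C)c1OC)O[C@H](c1ccc(O[Si](C)(C)C(C)(C)C)cc1)CC2O[Si](CC)(CC)CC
A6 | alternative 3 | (S)-1-[4-(tert-butyldimethylsilyloxy)phenyl]prop-2-en-1-yl 2-[1-(tert-butyldimethylsilyloxy)ethenyl]-3,4,5-trimethoxyphenyl ether | COc1c(OC)c(C(=C)O[Si](C)(C)C(C)(C)C)c(cc1OC)O[C@H](c1ccc(O[Si](C)(C)C(C)(C)C)cc1)C=C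
A7 | alternative 3 | (2S)-4-(tert-butyldimethylsilyloxy)-5,6,7-trimethoxy-2-[4-(tert-butyldimethylsilyloxy)phenyl]-2H-chromene | COc1c(OC)c2c(cc1OC)O[C@H](c1ccc(O[Si](C)(C)C(C)(C)C)cc1)C=C2O[Si](C)(C)C(C)(C)C
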